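Plan (germacrane numbering: C7 carries the isopropyl group, C6 the O‑cinnamoyl group, C8 the OH; oxiranes at C4–C5 and C1–C10; ring C1…C10)
- Cuts, in retrosynthetic order: the C1–C10 oxirane oxygen (back to a (Z)‑C1=C10 olefin); the C1–C10 bond itself by ring‑closing metathesis, which opens the ten‑membered ring; the O6–acyl/C8–H pair (Evans–Tishchenko, back to a C8 ketone); C8–C9 (methallyl Grignard on a Weinreb amide); C6–C7 (Evans aldol); the C1 vinyl end (ozonolysis/Wittig on nerol).
- Forward: nerol supplies C1–C6 and C15 with its Z olefin (oxirane C4–C5 first); the chain grows C6 → C7/C8 → C9/C10; the cyclodecene is closed at C1=C10 from the open chain that already holds the oxirane and the ester; the C1–C10 oxirane comes last. No protecting group is used.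
- Enabling feature: both oxiranes are cis‑fused to the ten‑membered ring (C3/C6 cis on C4–C5, C2/C9 cis on C1–C10). The first is a turn element that brings the C1 and C10 chain ends together. The second requires exactly the (Z)‑cyclodecene that metathesis of the C1 vinyl with the C10 methallyl unit should give. The C8 hydroxyl sits homoallylic to C10 and guides the last oxygen.
- Stereochemistry: C4/C5 from Sharpless epoxidation of nerol (D‑(−)‑tartrate); C6/C7 from the (S)‑benzyl oxazolidinone in the syn‑aldol; C8 from intramolecular 1,3‑anti hydride delivery, which also puts the cinnamate on O6 only; C1/C10 from C8–OH‑directed epoxidation of the Z olefin.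

Key step: step 9

Assumption: (4S)‑4‑benzyl‑3‑(3‑methylbutanoyl)‑1,3‑oxazolidin‑2‑one, 2‑methylallylmagnesium chloride (THF solution) and D‑(−)‑diethyl tartrate are taken as catalogue items.

Step 1
Reactants: 1 nerol [(2Z)-3,7-dimethylocta-2,6-dien-1-ol]
Product: 2 [(2R,3S)-3-methyl-3-(4-methylpent-3-en-1-yl)oxiran-2-yl]methanol
Conditions: Ti(OiPr)4 (10 mol%), D‑(−)‑diethyl tartrate (12 mol%), t‑BuOOH, 4 Å MS, CH2Cl2, −20 °C
Reagents that add atoms: tert-butyl hydroperoxide CC(C)(C)OO
Why: Sharpless asymmetric epoxidation acts only on the allylic C2=C3 olefin and leaves the remote isopropylidene, the D‑(−)‑tartrate catalyst delivers oxygen to the face that gives the (2R,3S) oxirane (future C5 R, C4 S), and the Z geometry of nerol fixes the cis relation of the two carbon substituents.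

Step 2
Reactants: 2 [(2R,3S)-3-methyl-3-(4-methylpent-3-en-1-yl)oxiran-2-yl]methanol
Product: 4 3-[(2S,3R)-3-(hydroxymethyl)-2-methyloxiran-2-yl]propanal, via ozonide 3 (not isolated)
Conditions: O3, CH2Cl2, −78 °C; then PPh3, −78 °C → rt
Reagents that add atoms: ozone [O-][O+]=O
Why: Ozonolysis cleaves the only remaining C=C and reductive work‑up of the 1,2,4‑trioxolane should give the aldehyde, while the oxirane and its two stereocentres are not involved.

Step 3
Reactants: 4 3-[(2S,3R)-3-(hydroxymethyl)-2-methyloxiran-2-yl]propanal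
Product: 5 [(2R,3S)-3-(but-3-en-1-yl)-3-methyloxiran-2-yl]methanol
Conditions: Ph3PCH3Br (2.6 equiv), KOtBu (2.5 equiv), THF, 0 °C
Reagents that add atoms: methyltriphenylphosphonium bromide C[P+](c1ccccc1)(c1ccccc1)c1ccccc1.[Br-]
Why: Wittig methylenation of the aldehyde with the unstabilised ylide should give the terminal vinyl group (future C1), the extra equivalent of ylide only deprotonating the hydroxyl, which returns on work‑up.

Step 4
Reactants: 5 [(2R,3S)-3-(but-3-en-1-yl)-3-methyloxiran-2-yl]methanol
Product: 6 (2S,3S)-3-(but-3-en-1-yl)-3-methyloxirane-2-carbaldehyde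
Conditions: TEMPO (10 mol%), PhI(OAc)2, CH2Cl2, rt
Reagents that add atoms: none
Why: Oxoammonium (TEMPO) oxidation of the primary alcohol stops at the aldehyde under nearly neutral conditions that an acid‑sensitive trisubstituted oxirane tolerates, and the oxirane carbon next to the aldehyde cannot enolise, so no stereocentre is at risk.

Step 5
Reactants: 6 (2S,3S)-3-(but-3-en-1-yl)-3-methyloxirane-2-carbaldehyde; 7 (4S)-4-benzyl-3-(3-methylbutanoyl)-1,3-oxazolidin-2-one
Product: 10 (4S)-4-benzyl-3-[(2S,3S)-3-[(2R,3S)-3-(but-3-en-1-yl)-3-methyloxiran-2-yl]-3-hydroxy-2-(propan-2-yl)propanoyl]-1,3-oxazolidin-2-one, via Z boron enolate 8 (not isolated), via boron aldolate 9 (not isolated)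
Conditions: n‑Bu2BOTf, Et3N, CH2Cl2, −78 → 0 °C; then 6, −78 → 0 °C; pH 7 buffer, MeOH, 30% H2O2, 0 °C
Reagents that add atoms: none
Why: Evans syn‑aldol reaction, in which the (Z)‑boron enolate reacts through a closed chair (Zimmerman–Traxler) transition state on the enolate face away from the benzyl group, should set C7 and C6 as the 2,3‑syn pair (future 7R, 6S) under reagent control that overrides the small facial bias of the epoxy aldehyde.

Step 6
Reactants: 10 (4S)-4-benzyl-3-[(2S,3S)-3-[(2R,3S)-3-(but-3-en-1-yl)-3-methyloxiran-2-yl]-3-hydroxy-2-(propan-2-yl)propanoyl]-1,3-oxazolidin-2-one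
Product: 11 (2S,3S)-3-[(2R,3S)-3-(but-3-en-1-yl)-3-methyloxiran-2-yl]-3-hydroxy-N-methoxy-N-methyl-2-(propan-2-yl)propanamide
Conditions: MeNHOMe·HCl, AlMe3, THF, −20 → 0 °C; Rochelle salt work‑up
Reagents that add atoms: N,O-dimethylhydroxylamine hydrochloride CNOC.Cl
Why: Aluminium amide transamidation (Weinreb amide formation), guided to the exocyclic imide carbonyl by the aluminium alkoxide of the free β‑hydroxyl, should release the auxiliary without touching a stereocentre, the low temperature and coordinating solvent keeping the oxirane closed.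

Step 7
Reactants: 11 (2S,3S)-3-[(2R,3S)-3-(but-3-en-1-yl)-3-methyloxiran-2-yl]-3-hydroxy-N-methoxy-N-methyl-2-(propan-2-yl)propanamide; 12 (2-methylprop-2-en-1-yl)magnesium chloride
Product: 14 (1S,2S)-1-[(2R,3S)-3-(but-3-en-1-yl)-3-methyloxiran-2-yl]-1-hydroxy-5-methyl-2-(propan-2-yl)hex-5-en-3-one, via magnesium tetrahedral adduct 13 (not isolated)
Conditions: 12 (3 equiv), THF, −78 → −20 °C; cold pH 7 buffer quench
Reagents that add atoms: none
Why: Grignard acylation of a Weinreb amide stops at the ketone because the chelated tetrahedral adduct survives until the quench, the first equivalent of reagent only deprotonates the hydroxyl, and the cold neutral quench should keep the β,γ‑olefin out of conjugation and C7 unepimerised.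

Step 8
Reactants: 14 (1S,2S)-1-[(2R,3S)-3-(but-3-en-1-yl)-3-methyloxiran-2-yl]-1-hydroxy-5-methyl-2-(propan-2-yl)hex-5-en-3-one; 15 (E)-cinnamaldehyde [(2E)-3-phenylprop-2-enal]
Product: 17 (1S,2R,3R)-1-[(2R,3S)-3-(but-3-en-1-yl)-3-methyloxiran-2-yl]-3-hydroxy-5-methyl-2-(propan-2-yl)hex-5-en-1-yl (2E)-3-phenylprop-2-enoate, via samarium-bound hemiacetal 16 (not isolated)
Conditions: SmI2 (30 mol%), 15 (5 equiv), THF, −10 °C, dark
Reagents that add atoms: none
Why: Evans–Tishchenko reduction, in which the samarium‑bound hemiacetal of O6 with cinnamaldehyde passes its hydride through a six‑membered chair to the C8 ketone, should give the 1,3‑anti carbinol (8R) and leave the cinnamoyl group on O6 alone, so that the ester position and the C8 configuration are set in one event.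

Step 9
Reactants: 17 (1S,2R,3R)-1-[(2R,3S)-3-(but-3-en-1-yl)-3-methyloxiran-2-yl]-3-hydroxy-5-methyl-2-(propan-2-yl)hex-5-en-1-yl (2E)-3-phenylprop-2-enoate
Product: 18 (1(10)Z,4S,5R,6S,7R,8R)-4,5-epoxygermacr-1(10)-ene-6,8-diol 6-[(2E)-3-phenylprop-2-enoate]
Conditions: Grubbs II (15 mol%, in portions), toluene (1 mM), 80 °C, Ar sparge
Reagents that add atoms: none
Why: Ring‑closing olefin metathesis: the ruthenium carbene initiates at the monosubstituted C1 vinyl group, the new alkylidene adds to the 1,1‑disubstituted C10 methallyl olefin in a [2+2] step, and cycloreversion of the ruthenacyclobutane forms the C1=C10 bond and releases ethene. The closest known reaction type is metathesis macrocyclisation of a 1‑alkene onto a 2‑methyl‑1‑alkene to give a trisubstituted olefin in a nine‑ to eleven‑membered carbocycle or lactone. One ring is closed, the ten‑membered carbocycle, by end‑to‑end union of the chain termini C1 and C10. No stereocentre is formed; the new stereo element is the olefin geometry, which should be Z because an (E)‑cyclodecene that also holds the cis‑fused C4–C5 oxirane is far more strained, and Z is what the cis‑fused C1–C10 oxirane of the target needs. The step needs ring closure over oligomerisation and reaction at the methallyl olefin and not at the cinnamate C=C; high dilution and the turn imposed by the cis‑oxirane (C3 and C6 on one side) should secure the first, and the low metathesis reactivity of the conjugated, 1,2‑disubstituted, aryl‑capped enoate the second. Loss of ethene makes the closure irreversible.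

Step 10
Reactants: 18 (1(10)Z,4S,5R,6S,7R,8R)-4,5-epoxygermacr-1(10)-ene-6,8-diol 6-[(2E)-3-phenylprop-2-enoate]
Product: 19 (1R,4S,5R,6S,7R,8R,10S)-1,10:4,5-diepoxygermacrane-6,8-diol 6-[(2E)-3-phenylprop-2-enoate] (CNP0272646.1)
Conditions: VO(acac)2 (5 mol%), t‑BuOOH (decane), CH2Cl2, 0 °C → rt
Reagents that add atoms: tert-butyl hydroperoxide CC(C)(C)OO
Why: Vanadium‑catalysed hydroxyl‑directed epoxidation of a homoallylic alcohol, in which the C8 vanadate ester delivers the peroxidic oxygen through a chair‑like array (O8–C8–C9–C10) with C7 and the C10=C1 bond pseudo‑equatorial (the alternative is ruled out by the Z substituent C2), should place the new C10–O bond 1,3‑syn to C8–O (10S, 1R) with retention of the olefin geometry as the cis ring fusion, while the electron‑poor cinnamate C=C and the existing oxirane do not react.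

Compound list
1 | nerol, (2Z)-3,7-dimethylocta-2,6-dien-1-ol | CC(C)=CCC/C(C)=C\CO | starting material
2 | [(2R,3S)-3-methyl-3-(4-methylpent-3-en-1-yl)oxiran-2-yl]methanol | OC[C@H]1O[C@@]1(C)CCC=C(C)C | intermediate
3 | ozonide of 2: [(2R,3S)-3-[2-(5,5-dimethyl-1,2,4-trioxolan-3-yl)ethyl]-3-methyloxiran-2-yl]methanol (not isolated) | OC[C@H]1O[C@@]1(C)CCC1OOC(C)(C)O1 | intermediate
4 | 3-[(2S,3R)-3-(hydroxymethyl)-2-methyloxiran-2-yl]propanal | OC[C@H]1O[C@@]1(C)CCC=O | intermediate
5 | [(2R,3S)-3-(but-3-en-1-yl)-3-methyloxiran-2-yl]methanol | OC[C@H]1O[C@@]1(C)CCC=C | intermediate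
6 | (2S,3S)-3-(but-3-en-1-yl)-3-methyloxirane-2-carbaldehyde | O=C[C@H]1O[C@@]1(C)CCC=C | intermediate
7 | (4S)-4-benzyl-3-(3-methylbutanoyl)-1,3-oxazolidin-2-one | CC(C)CC(=O)N1C(=O)OC[C@@H]1Cc1ccccc1 | starting material
8 | (Z)-dibutylboron enolate of 7 (not isolated) | CC(C)/C=C(\OB(CCCC)CCCC)N1C(=O)OC[C@@H]1Cc1ccccc1 | intermediate
9 | dibutylboron aldolate of 10, O6–BBu2 (not isolated) | CC(C)[C@@H]([C@H](OB(CCCC)CCCC)[C@H]1O[C@@]1(C)CCC=C)C(=O)N1C(=O)OC[C@@H]1Cc1ccccc1 | intermediate
10 | (4S)-4-benzyl-3-[(2S,3S)-3-[(2R,3S)-3-(but-3-en-1-yl)-3-methyloxiran-2-yl]-3-hydroxy-2-(propan-2-yl)propanoyl]-1,3-oxazolidin-2-one | CC(C)[C@@H]([C@H](O)[C@H]1O[C@@]1(C)CCC=C)C(=O)N1C(=O)OC[C@@H]1Cc1ccccc1 | intermediate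
11 | (2S,3S)-3-[(2R,3S)-3-(but-3-en-1-yl)-3-methyloxiran-2-yl]-3-hydroxy-N-methoxy-N-methyl-2-(propan-2-yl)propanamide | CC(C)[C@@H]([C@H](O)[C@H]1O[C@@]1(C)CCC=C)C(=O)N(C)OC | intermediate
12 | (2-methylprop-2-en-1-yl)magnesium chloride | CC(=C)C[Mg]Cl | starting material
13 | bis(chloromagnesium) tetrahedral adduct of 11 and 12: C8 alkoxide still carrying N(OMe)Me, O6 as magnesium alkoxide (not isolated) | CC(C)[C@@H]([C@H](O[Mg]Cl)[C@H]1O[C@@]1(C)CCC=C)C(O[Mg]Cl)(CC(C)=C)N(C)OC | intermediate
14 | (1S,2S)-1-[(2R,3S)-3-(but-3-en-1-yl)-3-methyloxiran-2-yl]-1-hydroxy-5-methyl-2-(propan-2-yl)hex-5-en-3-one | CC(C)[C@@H]([C@H](O)[C@H]1O[C@@]1(C)CCC=C)C(=O)CC(C)=C | intermediate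
15 | (E)-cinnamaldehyde | O=C/C=C/c1ccccc1 | starting material
16 | samarium-bound hemiacetal of O6 of 14 with 15, drawn in the free O–H form (not isolated) | CC(C)[C@@H]([C@H](OC(O)/C=C/c1ccccc1)[C@H]1O[C@@]1(C)CCC=C)C(=O)CC(C)=C | intermediate
17 | (1S,2R,3R)-1-[(2R,3S)-3-(but-3-en-1-yl)-3-methyloxiran-2-yl]-3-hydroxy-5-methyl-2-(propan-2-yl)hex-5-en-1-yl (2E)-3-phenylprop-2-enoate | CC(C)[C@@H]([C@H](OC(=O)/C=C/c1ccccc1)[C@H]1O[C@@]1(C)CCC=C)[C@H](O)CC(C)=C | intermediate
18 | (1(10)Z,4S,5R,6S,7R,8R)-4,5-epoxygermacr-1(10)-ene-6,8-diol 6-(E)-cinnamate (ten-membered ring, cis-fused C4–C5 oxirane, free 8-OH) | CC(C)[C@H]1[C@H](OC(=O)/C=C/c2ccccc2)[C@H]2O[C@@]2(C)CC/C=C(/C)C[C@H]1O | intermediate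
19 | (1R,4S,5R,6S,7R,8R,10S)-1,10:4,5-diepoxygermacrane-6,8-diol 6-(E)-cinnamate, CNP0272646.1 | CC(C)[C@H]1[C@H](OC(=O)/C=C/c2ccccc2)[C@H]2O[C@@]2(C)CC[C@H]2O[C@@]2(C)C[C@H]1O | target

Total steps: 10. Longest linear sequence: 10 steps (nerol to 19).

Steps most likely to fail

Step 9 (ring closure). What may go wrong is intermolecular metathesis (oligomerisation) outpacing closure of the strained ten‑membered ring, or the ruthenium alkylidene engaging the cinnamate C=C. The fallback inverts the order of ring closure and ester formation. It sets out from ketone 14: ring‑closing metathesis (second‑generation Hoveyda–Grubbs catalyst, toluene, 1 mM, 80 °C) is run before any enoate is present and with an sp2 carbon (C8) in the ring, and should give (1(10)Z,4S,5R,6S,7S)-4,5-epoxy-6-hydroxygermacr-1(10)-en-8-one F1. The Evans–Tishchenko reaction of F1 with cinnamaldehyde (SmI2 cat., THF, −10 °C) then sets C8 and puts the cinnamate on O6, and the route is rejoined at 18.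

Step 10 (last epoxidation). What may go wrong is delivery of oxygen to the wrong face of C1=C10, if the ring conformer that holds O8 over the olefin is not populated, or transannular opening of an oxirane at the Lewis‑acidic vanadium centre. The fallback replaces hydroxyl direction by reagent control. It sets out from 18, which is epoxidised with a fructose‑derived chiral ketone and Oxone (Shi epoxidation, K2CO3 buffer, MeCN–dimethoxymethane–water, 0 °C), using the ketone enantiomer that is matched to the required face. This metal‑free dioxirane should prefer the electron‑rich trisubstituted olefin over the cinnamate and leads directly to 19 (no new compound, F0).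

Step 8 (Evans–Tishchenko with an enal). What may go wrong is slow hydride transfer from the conjugated hemiacetal, so that retro‑aldol cleavage or drift of the β,γ‑olefin into conjugation competes, or migration of the acyl group from O6 to O8. The fallback separates reduction and acylation. It sets out from 14: hydroxyl‑directed 1,3‑anti reduction (Me4NBH(OAc)3, MeCN/AcOH, −30 °C, Evans–Saksena reduction) should give the anti‑diol F2. The less hindered 8‑OH, flanked by a CH2 group, is silylated selectively (TESCl, imidazole, CH2Cl2, −40 °C) to give the 8‑O‑triethylsilyl ether F3. The 6‑OH is acylated with (E)‑cinnamoyl chloride (pyridine, DMAP, 0 °C) to give the silyl ether cinnamate F4. Pyridine‑buffered HF·pyridine (THF, 0 °C) removes the silyl group, and the route is rejoined at 17.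

Further compounds
F1 | step 9 | (1(10)Z,4S,5R,6S,7S)-4,5-epoxy-6-hydroxygermacr-1(10)-en-8-one | CC(C)[C@H]1[C@H](O)[C@H]2O[C@@]2(C)CC/C=C(/C)CC1=O
F0 | step 10 | none | none
F2 | step 8 | (1S,2R,3R)-1-[(2R,3S)-3-(but-3-en-1-yl)-3-methyloxiran-2-yl]-5-methyl-2-(propan-2-yl)hex-5-ene-1,3-diol (anti-diol; 17 without the cinnamoyl group) | CC(C)[C@@H]([C@H](O)[C@H]1O[C@@]1(C)CCC=C)[C@H](O)CC(C)=C
F3 | step 8 | 8-O-triethylsilyl ether of F2 (O6–H free, same configuration at all centres) | CC(C)[C@@H]([C@H](O)[C@H]1O[C@@]1(C)CCC=C)[C@H](O[Si](CC)(CC)CC)CC(C)=C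
F4 | step 8 | 6-O-(E)-cinnamate of F3 (8-O-triethylsilyl ether of 17) | CC(C)[C@@H]([C@H](OC(=O)/C=C/c1ccccc1)[C@H]1O[C@@]1(C)CCC=C)[C@H](O[Si](CC)(CC)CC)CC(C)=C
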